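# Proposed synthesis of 2-[(3S,5R)-3,5-dimethyl-5-[(2R,5E,9E)-2-methyl-10-phenyldeca-5,9-dien-1-yl]-1,2-dioxolan-3-yl]acetic acid (CNP0260904.3)

## The problem

The target is a 3,3,5,5-tetrasubstituted 1,2-dioxolane, numbered here from the carboxyl carbon C1 (ring = C3, C4, C5, with O1 on C5 and O2 on C3). C3 carries a methyl group and the C2–C1 acetic acid arm; C5 carries a methyl group and the C6–C15 chain, which holds a methyl stereocentre at C7, an (E)-alkene at C10=C11 and an (E)-styryl unit at C14=C15. The chain can be lengthened at many points, but the ring cannot be made by substitution: C3 and C5 are fully substituted, oxygen-bearing carbons, so each C–O bond has to come from capture of a cation or a Michael acceptor by peroxide oxygen. Of the three stereocentres (3S, 5R, 7R; the two ring methyl groups trans) only C7 can be bought. C3 and C5 each distinguish a methyl group from a CH2R group, are insulated from each other by C4 and from C7 by C6, so none of them can be counted on to control another; without reagent control the diastereomers must be separated, which is possible only because C7 is homochiral. Three features are fragile: the O–O bond (hydrides, low-valent metals, phosphines, hydrogenation and organolithiums are excluded once it exists), the β-peroxy carboxyl group (enolization at C2 can expel the peroxide oxygen from C3 and open the ring), and the 1,5-diene, which is a π-nucleophile toward any cation and must keep both E geometries. The feature that makes the key step possible is that C5 with its methyl group, C6 and O1 is a methyl ketone in disguise, while C4–C3(CH3)–C2–C1 is the carbon skeleton of a methallyl ester with C4 as the CH2 terminus; joined through O1–O2, the ring is the formal [3+2] adduct of a C5 peroxycarbenium ion and that alkene.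

## Retrosynthesis

**C1 acid from its ester.** Target 23 is taken back to methyl ester 22. No skeletal bond is cut; the acid stays masked as the methyl ester because a free acid would consume the Lewis acid of the ring-forming step and the carbanion of the olefination. The forward hydrolysis must favour acyl substitution over enolization of the β-peroxy ester.

**C10=C11.** The C10=C11 double bond of 22 is cut to aldehyde 15 (C1–C10, all three stereocentres) and the tetrazolyl sulfone 20 (C11–C15 and the phenyl ring). This cut removes both alkenes from the ring-bearing fragment, so no π-nucleophile is present when C5 is cationic; a C10 alkene would sit where it closes a six-membered ring (C5–C10) onto that cation. Cutting at C14=C15 would leave exactly that alkene in place, and cross-metathesis at C10=C11 would give statistical mixtures and touch the styrene. The forward Julia–Kocienski olefination must be E-selective and use only a stabilized carbanion at low temperature.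

**C10 oxidation level.** Aldehyde 15 comes from alcohol 14 and this from silyl ether 13. The unveiling must be non-basic and non-reducing, which points to HF·pyridine and a periodinane.

**C4–C5 and O2–C3 (key disconnection).** Dioxolane 13 is cut across C4–C5 and O2–C3 into the silylperoxy ketal 9 and methyl 3-methylbut-3-enoate 10. This makes both fully substituted peroxide carbons in one convergent step and brings C1 in at the correct oxidation level. The neighbouring cut (C3–C4 and O1–C5) would need C1 as a protected alcohol, and a cut of C–O bonds only would need the whole carbon skeleton with a configured tertiary hydroperoxide. The precursors are far simpler: 9 has only the C7 stereocentre and 10 is achiral and commercial. The forward reaction must ionize the methoxy group and not the silylperoxy group, must be attacked by the CH2 terminus of 10, and must close the ring faster than the C3 cation loses a proton. No stereocontrol at C3 or C5 is expected.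

**Peroxide oxygens.** Ketal 9 is the O-silyl derivative of hydroperoxy ketal 8, which arises from dimethyl ketal 7 by exchange of one methoxy group for OOH. The dimethyl ketal therefore serves twice, as ketone protection and as the substrate for perhydrolysis. The forward exchange must stop after one methoxy group.

**C5–C10 and the C7 stereocentre.** Ketal 7 is traced through alcohol 6, alkene ketal 4 and ketone 3 to (R)-citronellic acid 1. The carboxyl carbon of 1 becomes C5, its C3 becomes C7 and its alkene carbon C6 becomes C10. Two bonds change: the C5–CH3 bond is made by adding a methyl nucleophile to the carboxylate, and the isopropylidene group is cut off by ozone. C7 lies β to the carbonyl throughout and cannot epimerize.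

**Sulfone 20.** The C–S bond is cut to alcohol 18 (thioether 19 as intermediate), and the C12–C13 bond to cinnamyl bromide 16 and an acetate ester enolate (ester 17). The (E)-styryl geometry is bought with 16.

## Roads not taken

**Alternative 1:** Both C–O bonds of the ring (O1–C5 and O2–C3) are cut, and the whole chain is first assembled as the β,β-disubstituted enone A1. In the forward step a primary-amine salt of the 9-amino-9-deoxy-epi-cinchona family forms an iminium ion with A1, aqueous H2O2 adds at C5, and the β-hydroperoxy ketone closes onto the carbonyl to give dioxolanol A2.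
- Merits: it is the only plan that addresses the configuration of C5 with a catalyst; it uses no cation, so the diene can be present; and C10 needs no protecting group.
- Weak points: the known reaction type covers enones with one β-substituent. With A1 the iminium ion is hindered, its geometry can scramble through the dienamine, and the catalyst must tell a methyl group from a CH2R group at a fully substituted β-carbon. A2 is also not yet the target skeleton: the C2–C3 bond still has to be made by ionizing C3 to a cyclic peroxycarbenium ion and trapping it with an acetate nucleophile, with the diene present and with no element to control C3. The route to A1 is fully linear.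
- Comparison: if the hydroperoxidation were selective, only the two C3 epimers would have to be separated, which is better than four diastereomers. The chosen plan sets against this that each of its bond-forming steps belongs to a demonstrated reaction class, that it is convergent, and that the C1–C3 unit arrives intact with the alkene.

**Alternative 2:** O2–C3 and C1–C2 are cut. With Pd(OAc)2, benzoquinone and CO in methanol, the tertiary hydroperoxide A3 would add across its methallyl alkene (closing the ring) and the C2–palladium bond would be carbonylated to ester A4, which is identical with ester 22.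
- Merits: the product is one step from the target; the alkylpalladium intermediate has no β-hydrogen, so carbonylation is its natural fate; and the side chain needs no late olefination.
- Weak points: A3 with a defined C5 has no good source, because tertiary hydroperoxides are made through cations, so the diastereomer problem is only moved upstream. Divalent palladium with hydroperoxides tends to transfer oxygen to alkenes instead of keeping the O–O bond, and any zerovalent palladium formed reduces peroxides. The C10=C11 and styryl alkenes compete for the metal and for CO, and C3 is again uncontrolled.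
- Comparison: on paper this is the shortest endgame and is better in step economy. The chosen plan accepts four steps after ring formation in exchange for a key step with close precedent and no redox-active metal near the peroxide or the diene.

**Alternative 3:** The ring is cut the other way round (C3–C4 and O1–C5). SnCl4 ionizes the small silylperoxy ketal A5 to a C3 peroxycarbenium ion, the CH2 terminus of the chain alkene A6 attacks it, and the tertiary C5 cation is closed by peroxide oxygen to give A7.
- Merits: A6 is an unfunctionalized 2-methyl-1-alkene, exactly the nucleophile class for which the annulation is established, and the C5 cation has no electron-withdrawing neighbour. No β-peroxy ester exists until the very end, so the base-mediated olefination is safer. In these two respects this road is stronger than the chosen one.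
- Weak points: C1 arrives as a benzoate-protected alcohol, so the endgame needs ester removal and oxidation to the acid in the presence of the diene, and two primary oxygens have to be unveiled in order. The β-benzoyloxy ketal A5 is prone to β-elimination, and its cation is destabilized and can be intercepted by the benzoate carbonyl. Stereocontrol at C3 and C5 is no better.
- Comparison: the chosen plan sets against the better nucleophile the correct oxidation level of C1 from the start, a commercial alkene partner, a shorter endgame, and a stepwise rescue (vinylogous Mukaiyama addition, then peroxy-Michael closure) that exists only in the ester series.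

Key step: step 7

Assumption: (R)-citronellic acid of high enantiomeric purity is taken as a purchasable source of C7; it is otherwise one Pinnick oxidation away from (R)-citronellal.

## Route

Step 1
Reactants: 1 (R)-citronellic acid [(3R)-3,7-dimethyloct-6-enoic acid]
Product: 3 (4R)-4,8-dimethylnon-7-en-2-one, via dilithium gem-diolate 2 (not isolated)
Conditions: MeLi (2.2 equiv), Et2O, 0 °C → rt; inverse quench into cold 1 M HCl
Reagents that add atoms: methyllithium, [Li]C
Why: Addition of methyllithium to a lithium carboxylate (the classical acid-to-methyl-ketone conversion) stops at gem-diolate 2, which releases the ketone only in the inverse acidic quench after excess reagent is destroyed; the stereocentre is β to the carbonyl and is not touched.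

Step 2
Reactants: 3 (4R)-4,8-dimethylnon-7-en-2-one
Product: 4 (6R)-8,8-dimethoxy-2,6-dimethylnon-2-ene
Conditions: HC(OMe)3, MeOH, cat. PPTS, rt; Et3N quench
Reagents that add atoms: trimethyl orthoformate, COC(OC)OC
Why: Acid-catalysed ketalization driven by the orthoformate as water scavenger; the weak pyridinium acid should avoid addition of methanol to, or Prins-type closure of, the trisubstituted alkene.

Step 3
Reactants: 4 (6R)-8,8-dimethoxy-2,6-dimethylnon-2-ene
Product: 6 (4R)-6,6-dimethoxy-4-methylheptan-1-ol, via aldehyde 5 (not isolated)
Conditions: O3, CH2Cl2/MeOH, NaHCO3, −78 °C; then NaBH4, −78 °C → rt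
Reagents that add atoms: ozone, [O-][O+]=O
Why: Ozonolysis with reductive borohydride work-up: ozone cleaves the only alkene and NaBH4 reduces aldehyde 5 and the peroxidic cleavage products to the primary alcohol; the ketal is inert to hydride and the bicarbonate buffer keeps it from hydrolysing.

Step 4
Reactants: 6 (4R)-6,6-dimethoxy-4-methylheptan-1-ol
Product: 7 tert-butyl{[(4R)-6,6-dimethoxy-4-methylheptyl]oxy}diphenylsilane
Conditions: TBDPSCl, imidazole, CH2Cl2, 0 °C → rt
Reagents that add atoms: tert-butyl(chloro)diphenylsilane, CC(C)(C)[Si](Cl)(c1ccccc1)c1ccccc1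
Why: Standard silylation of a primary alcohol; the tert-butyldiphenylsilyl ether is chosen because it must outlast the acid of step 5 and SnCl4 in step 7 and still fall to HF·pyridine.

Step 5
Reactants: 7 tert-butyl{[(4R)-6,6-dimethoxy-4-methylheptyl]oxy}diphenylsilane
Product: 8 (4R)-7-{[tert-butyl(diphenyl)silyl]oxy}-2-methoxy-4-methylheptan-2-yl hydroperoxide (both C2 epimers)
Conditions: anhydrous H2O2 in Et2O (1.5 equiv), cat. camphorsulfonic acid, 0 °C; NaHCO3 quench
Reagents that add atoms: hydrogen peroxide, OO
Why: Acid-catalysed perhydrolysis of a ketal: reversible ionization and capture by H2O2 exchanges one methoxy group for OOH, and a small excess of peroxide, catalytic acid and low temperature are meant to stop at the mono-exchange; the new ketal centre forms as both epimers, which is immaterial because it becomes planar in step 7.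

Step 6
Reactants: 8 (4R)-7-{[tert-butyl(diphenyl)silyl]oxy}-2-methoxy-4-methylheptan-2-yl hydroperoxide
Product: 9 triethyl({(4R)-7-{[tert-butyl(diphenyl)silyl]oxy}-2-methoxy-4-methylheptan-2-yl}peroxy)silane (both C2 epimers)
Conditions: Et3SiOTf, Et3N, CH2Cl2, −78 → 0 °C
Reagents that add atoms: triethylsilyl trifluoromethanesulfonate, CC[Si](CC)(CC)OS(=O)(=O)C(F)(F)F
Why: O-Silylation of a hydroperoxide with a silyl triflate and an amine base, which at low temperature should be faster than any ionization of the ketal; the silyl group later leaves from oxygen in the ring closure.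

Step 7
Reactants: 9 triethyl({(4R)-7-{[tert-butyl(diphenyl)silyl]oxy}-2-methoxy-4-methylheptan-2-yl}peroxy)silane; 10 methyl 3-methylbut-3-enoate
Product: 13 methyl 2-[(3S,5R)-5-[(2R)-5-{[tert-butyl(diphenyl)silyl]oxy}-2-methylpentyl]-3,5-dimethyl-1,2-dioxolan-3-yl]acetate, via peroxycarbenium ion 11 (not isolated), via tertiary carbocation 12 (not isolated)
Conditions: 10 (3 equiv), SnCl4 (1.5 equiv), CH2Cl2, −78 → −40 °C; aq. NaHCO3; SiO2 chromatography, then preparative HPLC
Reagents that add atoms: none
Why: SnCl4 removes the methoxy group of 9, whose oxygen is more basic than the silylated peroxide oxygen, and leaves the peroxycarbenium ion 11, planar at C5. The unsubstituted CH2 terminus of 10 attacks C5 in the Markovnikov sense (C4–C5) to give the tertiary cation 12 at C3, which is captured by the silyl-bearing peroxide oxygen (O2–C3), after which chloride takes the triethylsilyl group. The dioxolane is thus closed by intramolecular recombination of a cation with an oxygen lone pair through the five-membered array C3–C4–C5–O1–O2; no bond at C3 is broken, so the exo/endo distinction does not arise. The closest known reaction type is the SnCl4-promoted annulation of triethylsilylperoxy ketals of ketones with 1,1-disubstituted alkenes to 3,3,5,5-tetrasubstituted 1,2-dioxolanes; here the alkene carries an ester two atoms from the cationic centre, which lowers its nucleophilicity and binds part of the Lewis acid, hence the excess of 10 and more than one equivalent of SnCl4. C5 is set in the C–C bond formation, where the only bias is the C7 methyl group across an acyclic CH2, and C3 in the ring closure, where methyl and CH2CO2Me differ little; all four C3/C5 diastereomers are therefore expected, and 13 (5R, ring methyl groups trans) is to be isolated by chromatography and assigned by NOE measurements. The step needs chemoselective ionization of OMe over OOSiEt3, attack by the CH2 terminus, and ring closure ahead of proton loss from 12: the first is inherent in the silylperoxy ketal, the second in the 1,1-disubstitution of 10, and the third is favoured by low temperature and the absence of base. No other π-nucleophile competes, because C10 is held as a silyl ether.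

Step 8
Reactants: 13 methyl 2-[(3S,5R)-5-[(2R)-5-{[tert-butyl(diphenyl)silyl]oxy}-2-methylpentyl]-3,5-dimethyl-1,2-dioxolan-3-yl]acetate
Product: 14 methyl 2-[(3S,5R)-5-[(2R)-5-hydroxy-2-methylpentyl]-3,5-dimethyl-1,2-dioxolan-3-yl]acetate
Conditions: HF·pyridine, pyridine, THF, 0 °C → rt
Reagents that add atoms: none
Why: Fluoride cleavage of the silyl ether under buffered, weakly acidic conditions; HF·pyridine is chosen over basic fluoride because it does not enolize the β-peroxy ester, and dialkyl peroxides are inert to it.

Step 9
Reactants: 14 methyl 2-[(3S,5R)-5-[(2R)-5-hydroxy-2-methylpentyl]-3,5-dimethyl-1,2-dioxolan-3-yl]acetate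
Product: 15 methyl 2-[(3S,5R)-3,5-dimethyl-5-[(2R)-2-methyl-5-oxopentyl]-1,2-dioxolan-3-yl]acetate
Conditions: Dess–Martin periodinane, NaHCO3, CH2Cl2, 0 °C → rt
Reagents that add atoms: none
Why: Dess–Martin oxidation of a primary alcohol to the aldehyde under buffered, non-reducing conditions that leave the O–O bond and the ester untouched.

Step 10
Reactants: 16 cinnamyl bromide [(E)-(3-bromoprop-1-en-1-yl)benzene]
Product: 17 tert-butyl (4E)-5-phenylpent-4-enoate
Conditions: tert-butyl acetate, LiN(i-Pr)2, THF, −78 °C; then 16, −78 → 0 °C
Reagents that add atoms: tert-butyl acetate, CC(=O)OC(C)(C)C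
Why: SN2 alkylation of the lithium enolate of tert-butyl acetate by a primary allylic bromide; the bulky ester suppresses Claisen self-condensation and the (E)-styryl geometry of 16 is carried over unchanged.

Step 11
Reactants: 17 tert-butyl (4E)-5-phenylpent-4-enoate
Product: 18 (4E)-5-phenylpent-4-en-1-ol
Conditions: LiAlH4, Et2O, 0 °C; aqueous work-up
Reagents that add atoms: none
Why: Hydride reduction of an ester to the primary alcohol; the isolated styryl alkene is inert to LiAlH4.

Step 12
Reactants: 18 (4E)-5-phenylpent-4-en-1-ol
Product: 19 1-phenyl-5-{[(4E)-5-phenylpent-4-en-1-yl]sulfanyl}-1H-tetrazole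
Conditions: 1-phenyl-1H-tetrazole-5-thiol, PPh3, DIAD, THF, 0 °C → rt
Reagents that add atoms: 1-phenyl-1H-tetrazole-5-thiol, Sc1nnnn1-c1ccccc1
Why: Mitsunobu thioetherification of a primary alcohol with the acidic tetrazole thiol.

Step 13
Reactants: 19 1-phenyl-5-{[(4E)-5-phenylpent-4-en-1-yl]sulfanyl}-1H-tetrazole
Product: 20 1-phenyl-5-{[(4E)-5-phenylpent-4-en-1-yl]sulfonyl}-1H-tetrazole
Conditions: (NH4)6Mo7O24·4H2O (cat.), 30% aq. H2O2, EtOH, 0 °C → rt
Reagents that add atoms: hydrogen peroxide, OO
Why: Molybdate-catalysed oxidation of the sulfide to the sulfone, the usual way to Julia–Kocienski reagents; sulfur is oxidized much faster than a disubstituted alkene is epoxidized.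

Step 14
Reactants: 20 1-phenyl-5-{[(4E)-5-phenylpent-4-en-1-yl]sulfonyl}-1H-tetrazole; 15 methyl 2-[(3S,5R)-3,5-dimethyl-5-[(2R)-2-methyl-5-oxopentyl]-1,2-dioxolan-3-yl]acetate
Product: 22 methyl 2-[(3S,5R)-3,5-dimethyl-5-[(2R,5E,9E)-2-methyl-10-phenyldeca-5,9-dien-1-yl]-1,2-dioxolan-3-yl]acetate, via potassium sulfonyl carbanion 21 (not isolated)
Conditions: 20 (1.3 equiv), KN(SiMe3)2 (1.2 equiv), DME, −60 °C; then 15, −60 °C → rt; aq. NH4Cl
Reagents that add atoms: none
Why: Julia–Kocienski olefination: carbanion 21 adds to aldehyde 15, and Smiles rearrangement with loss of SO2 and the tetrazolone gives the C10=C11 alkene, the phenyltetrazolyl sulfone with a potassium base in DME being the combination that favours the E-alkene for unbranched partners. The sulfone is metalated first with a slight deficit of base, so the ester α-CH2 and the O–O bond meet only a stabilized carbanion at low temperature.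

Step 15
Reactants: 22 methyl 2-[(3S,5R)-3,5-dimethyl-5-[(2R,5E,9E)-2-methyl-10-phenyldeca-5,9-dien-1-yl]-1,2-dioxolan-3-yl]acetate
Product: 23 2-[(3S,5R)-3,5-dimethyl-5-[(2R,5E,9E)-2-methyl-10-phenyldeca-5,9-dien-1-yl]-1,2-dioxolan-3-yl]acetic acid
Conditions: LiOH, THF/MeOH/H2O, 0 °C → rt; then 1 M HCl to pH 3
Reagents that add atoms: lithium hydroxide, [Li+].[OH-]
Why: Saponification of a methyl ester, acyl substitution at low temperature being expected to outrun enolization of the β-peroxy ester; the peroxide carbons bear no hydrogen, so Kornblum–DeLaMare fragmentation is not possible.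

## Compound list

1 | (R)-citronellic acid, (3R)-3,7-dimethyloct-6-enoic acid | C[C@H](CCC=C(C)C)CC(=O)O | starting material
2 | dilithium (4R)-4,8-dimethylnon-7-ene-2,2-diolate | C[C@H](CCC=C(C)C)CC(C)([O-])[O-].[Li+].[Li+] | intermediate (not isolated)
3 | (4R)-4,8-dimethylnon-7-en-2-one | C[C@H](CCC=C(C)C)CC(C)=O | intermediate
4 | (6R)-8,8-dimethoxy-2,6-dimethylnon-2-ene | C[C@H](CCC=C(C)C)CC(C)(OC)OC | intermediate
5 | (4R)-6,6-dimethoxy-4-methylheptanal | C[C@H](CCC=O)CC(C)(OC)OC | intermediate (not isolated)
6 | (4R)-6,6-dimethoxy-4-methylheptan-1-ol | C[C@H](CCCO)CC(C)(OC)OC | intermediate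
7 | tert-butyl{[(4R)-6,6-dimethoxy-4-methylheptyl]oxy}diphenylsilane | C[C@H](CCCO[Si](c1ccccc1)(c1ccccc1)C(C)(C)C)CC(C)(OC)OC | intermediate
8 | (4R)-7-{[tert-butyl(diphenyl)silyl]oxy}-2-methoxy-4-methylheptan-2-yl hydroperoxide (both C2 epimers) | C[C@H](CCCO[Si](c1ccccc1)(c1ccccc1)C(C)(C)C)CC(C)(OC)OO | intermediate
9 | triethyl({(4R)-7-{[tert-butyl(diphenyl)silyl]oxy}-2-methoxy-4-methylheptan-2-yl}peroxy)silane (both C2 epimers) | COC(C)(C[C@H](C)CCCO[Si](c1ccccc1)(c1ccccc1)C(C)(C)C)OO[Si](CC)(CC)CC | intermediate
10 | methyl 3-methylbut-3-enoate | C=C(C)CC(=O)OC | starting material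
11 | peroxycarbenium ion: [(4R)-7-{[tert-butyl(diphenyl)silyl]oxy}-4-methylheptan-2-ylidene][(triethylsilyl)oxy]oxonium tetrachloro(methoxy)stannate | CC(=[O+]O[Si](CC)(CC)CC)C[C@H](C)CCCO[Si](c1ccccc1)(c1ccccc1)C(C)(C)C.CO[Sn-](Cl)(Cl)(Cl)Cl | intermediate (not isolated)
12 | tertiary carbocation: (7R)-10-{[tert-butyl(diphenyl)silyl]oxy}-1-methoxy-3,5,7-trimethyl-1-oxo-5-[(triethylsilyl)peroxy]decan-3-ylium tetrachloro(methoxy)stannate (C5 epimers) | COC(=O)C[C+](C)CC(C)(C[C@H](C)CCCO[Si](c1ccccc1)(c1ccccc1)C(C)(C)C)OO[Si](CC)(CC)CC.CO[Sn-](Cl)(Cl)(Cl)Cl | intermediate (not isolated)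
13 | methyl 2-[(3S,5R)-5-[(2R)-5-{[tert-butyl(diphenyl)silyl]oxy}-2-methylpentyl]-3,5-dimethyl-1,2-dioxolan-3-yl]acetate | C[C@H](CCCO[Si](c1ccccc1)(c1ccccc1)C(C)(C)C)C[C@]1(C)C[C@@](C)(CC(=O)OC)OO1 | intermediate
14 | methyl 2-[(3S,5R)-5-[(2R)-5-hydroxy-2-methylpentyl]-3,5-dimethyl-1,2-dioxolan-3-yl]acetate | C[C@H](CCCO)C[C@]1(C)C[C@@](C)(CC(=O)OC)OO1 | intermediate
15 | methyl 2-[(3S,5R)-3,5-dimethyl-5-[(2R)-2-methyl-5-oxopentyl]-1,2-dioxolan-3-yl]acetate | C[C@H](CCC=O)C[C@]1(C)C[C@@](C)(CC(=O)OC)OO1 | intermediate
16 | cinnamyl bromide, (E)-(3-bromoprop-1-en-1-yl)benzene | BrC/C=C/c1ccccc1 | starting material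
17 | tert-butyl (4E)-5-phenylpent-4-enoate | CC(C)(C)OC(=O)CC/C=C/c1ccccc1 | intermediate
18 | (4E)-5-phenylpent-4-en-1-ol | OCCC/C=C/c1ccccc1 | intermediate
19 | 1-phenyl-5-{[(4E)-5-phenylpent-4-en-1-yl]sulfanyl}-1H-tetrazole | S(CCC/C=C/c1ccccc1)c1nnnn1-c1ccccc1 | intermediate
20 | 1-phenyl-5-{[(4E)-5-phenylpent-4-en-1-yl]sulfonyl}-1H-tetrazole | O=S(=O)(CCC/C=C/c1ccccc1)c1nnnn1-c1ccccc1 | intermediate
21 | potassium (4E)-5-phenyl-1-[(1-phenyl-1H-tetrazol-5-yl)sulfonyl]pent-4-en-1-ide | [K+].[CH-](CC/C=C/c1ccccc1)S(=O)(=O)c1nnnn1-c1ccccc1 | intermediate (not isolated)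
22 | methyl 2-[(3S,5R)-3,5-dimethyl-5-[(2R,5E,9E)-2-methyl-10-phenyldeca-5,9-dien-1-yl]-1,2-dioxolan-3-yl]acetate | C[C@H](CC/C=C/CC/C=C/c1ccccc1)C[C@]1(C)C[C@@](C)(CC(=O)OC)OO1 | intermediate
23 | 2-[(3S,5R)-3,5-dimethyl-5-[(2R,5E,9E)-2-methyl-10-phenyldeca-5,9-dien-1-yl]-1,2-dioxolan-3-yl]acetic acid | C[C@H](CC/C=C/CC/C=C/c1ccccc1)C[C@]1(C)C[C@@](C)(CC(=O)O)OO1 | target

## Step count and least certain steps

Total: 15 steps. Longest linear sequence: 11 steps (steps 1–9, 14 and 15, from 1 to 23); the sulfone branch is 4 steps (steps 10–13).

**Step 7 (key step).** Three processes can spoil it.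
- The ester lowers the nucleophilicity of the alkene and ties up Lewis acid, so the peroxycarbenium ion may fragment before it is trapped.
- Proton loss from the C3 cation may outrun ring closure, because the C2 hydrogens are acidified by the ester.
- Facial selectivity at C5 and C3 is expected to be poor, so the wanted isomer is a minor part of a four-component mixture that may co-elute; alcohol 14 offers a second, more polar stage for separation.

The fallback sets out from 9 and returns at 13. It makes the C4–C5 bond first with a much stronger nucleophile and closes the ring afterwards by known peroxide chemistry. Methyl 3-methylbut-2-enoate is converted with LiN(i-Pr)2 and Me3SiCl into the silyl dienolate [(1-methoxy-3-methylbuta-1,3-dien-1-yl)oxy]trimethylsilane F1. Catalytic Me3SiOTf in CH2Cl2 at −78 °C should then join 9 and F1 at the γ-carbon (vinylogous Mukaiyama addition to the peroxycarbenium ion) to give methyl (2E,7R)-10-{[tert-butyl(diphenyl)silyl]oxy}-3,5,7-trimethyl-5-[(triethylsilyl)peroxy]dec-2-enoate F2. Brief HF·pyridine at 0 °C should remove only the silyl group on the peroxide and give methyl (2E,7R)-10-{[tert-butyl(diphenyl)silyl]oxy}-5-hydroperoxy-3,5,7-trimethyldec-2-enoate F3. Et2NH in CF3CH2OH then closes the ring by intramolecular peroxy-Michael addition (5-exo-trig) to the same set of diastereomers, from which 13 is separated. The stereochemical burden is unchanged.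

**Step 5.** Both C–O bonds of the ketal exchange under acid, so the reaction may run on to the gem-dihydroperoxide or back to the ketone. The fallback sets out from 7 and returns at 8. PPTS in wet acetone frees the ketone (4R)-7-{[tert-butyl(diphenyl)silyl]oxy}-4-methylheptan-2-one F4, Wittig methylenation with Ph3P=CH2 gives the alkene tert-butyl{[(4R)-4,6-dimethylhept-6-en-1-yl]oxy}diphenylsilane F5, and ozonolysis of F5 in CH2Cl2/MeOH at −78 °C without a reductant lets methanol trap the ketone O-oxide, which delivers 8 directly.

**Step 14.** The metalated sulfone or the intermediate alkoxide may enolize the β-peroxy ester, which would open the ring by β-elimination of the peroxide and scramble C3. Carbanion attack on the O–O bond or erosion of the E selectivity are further possibilities. The fallback sets out from 14 and returns at 23. LiOH gives the hydroxy acid 2-[(3S,5R)-5-[(2R)-5-hydroxy-2-methylpentyl]-3,5-dimethyl-1,2-dioxolan-3-yl]acetic acid F6, and Dess–Martin oxidation gives the aldehyde acid 2-[(3S,5R)-3,5-dimethyl-5-[(2R)-2-methyl-5-oxopentyl]-1,2-dioxolan-3-yl]acetic acid F7. F7 is converted into its potassium carboxylate with one equivalent of KN(SiMe3)2 and then treated with carbanion 21. A carboxylate cannot be enolized under these conditions, and the olefination gives 23 without a further step.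

**Step 15.** Hydroxide may enolize the ester in competition with acyl substitution, with the same ring opening as above. The fallback sets out from 22 and returns at 23: Me3SnOH in 1,2-dichloroethane at 60 °C cleaves the methyl ester through a tin–carbonyl complex without a free enolizing base; no new compound is involved.

## Further compounds

F1 | step 7 | [(1-methoxy-3-methylbuta-1,3-dien-1-yl)oxy]trimethylsilane | C=C(C)C=C(OC)O[Si](C)(C)C
F2 | step 7 | methyl (2E,7R)-10-{[tert-butyl(diphenyl)silyl]oxy}-3,5,7-trimethyl-5-[(triethylsilyl)peroxy]dec-2-enoate (C5 epimers) | C[C@H](CCCO[Si](c1ccccc1)(c1ccccc1)C(C)(C)C)CC(C)(C/C(C)=C/C(=O)OC)OO[Si](CC)(CC)CC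
F3 | step 7 | methyl (2E,7R)-10-{[tert-butyl(diphenyl)silyl]oxy}-5-hydroperoxy-3,5,7-trimethyldec-2-enoate (C5 epimers) | C[C@H](CCCO[Si](c1ccccc1)(c1ccccc1)C(C)(C)C)CC(C)(C/C(C)=C/C(=O)OC)OO
F4 | step 5 | (4R)-7-{[tert-butyl(diphenyl)silyl]oxy}-4-methylheptan-2-one | C[C@H](CCCO[Si](c1ccccc1)(c1ccccc1)C(C)(C)C)CC(C)=O
F5 | step 5 | tert-butyl{[(4R)-4,6-dimethylhept-6-en-1-yl]oxy}diphenylsilane | C[C@H](CCCO[Si](c1ccccc1)(c1ccccc1)C(C)(C)C)CC(C)=C
F6 | step 14 | 2-[(3S,5R)-5-[(2R)-5-hydroxy-2-methylpentyl]-3,5-dimethyl-1,2-dioxolan-3-yl]acetic acid | C[C@H](CCCO)C[C@]1(C)C[C@@](C)(CC(=O)O)OO1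
F7 | step 14 | 2-[(3S,5R)-3,5-dimethyl-5-[(2R)-2-methyl-5-oxopentyl]-1,2-dioxolan-3-yl]acetic acid | C[C@H](CCC=O)C[C@]1(C)C[C@@](C)(CC(=O)O)OO1
F0 | step 15 | none | none
A1 | alternative 1 | (3E,6R,9E,13E)-4,6-dimethyl-14-phenyltetradeca-3,9,13-trien-2-one | CC(=O)/C=C(\C)C[C@H](C)CC/C=C/CC/C=C/c1ccccc1
A2 | alternative 1 | (5R)-3,5-dimethyl-5-[(2R,5E,9E)-2-methyl-10-phenyldeca-5,9-dien-1-yl]-1,2-dioxolan-3-ol (C3 epimers) | C[C@H](CC/C=C/CC/C=C/c1ccccc1)C[C@]1(C)CC(C)(O)OO1
A3 | alternative 2 | (4R,6R,9E,13E)-2,4,6-trimethyl-14-phenyltetradeca-1,9,13-trien-4-yl hydroperoxide | C[C@H](CC/C=C/CC/C=C/c1ccccc1)C[C@](C)(CC(C)=C)OO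
A4 | alternative 2 | methyl 2-[(3S,5R)-3,5-dimethyl-5-[(2R,5E,9E)-2-methyl-10-phenyldeca-5,9-dien-1-yl]-1,2-dioxolan-3-yl]acetate | C[C@H](CC/C=C/CC/C=C/c1ccccc1)C[C@]1(C)C[C@@](C)(CC(=O)OC)OO1
A5 | alternative 3 | 3-methoxy-3-[(triethylsilyl)peroxy]butyl benzoate | COC(C)(CCOC(=O)c1ccccc1)OO[Si](CC)(CC)CC
A6 | alternative 3 | tert-butyl{[(4R)-4,6-dimethylhept-6-en-1-yl]oxy}diphenylsilane | C[C@H](CCCO[Si](c1ccccc1)(c1ccccc1)C(C)(C)C)CC(C)=C
A7 | alternative 3 | 2-[(3R,5R)-5-[(2R)-5-{[tert-butyl(diphenyl)silyl]oxy}-2-methylpentyl]-3,5-dimethyl-1,2-dioxolan-3-yl]ethyl benzoate | C[C@H](CCCO[Si](c1ccccc1)(c1ccccc1)C(C)(C)C)C[C@]1(C)C[C@@](C)(CCOC(=O)c2ccccc2)OO1
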